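| flask | substrate | free catalyst | temperature | remark | time |
|---|---|---|---|---|---|
| birch | 0.12 M | 0.2 mol% | 35 °C | the very flask that is asked about, followed so far |  |
| maple | 0.12 M | 0.2 mol% | 20 °C | run made earlier |  |
| flask | 0.12 M | 0.2 mol% | 35 °C |  | 80 min |

| run | time / min | target / % | substrate / % |
|---|---|---|---|
| birch | 2.50 | 43.2 | 44.8 |
| birch | 8.00 | 54.9 | 20.5 |
| birch | 15.0 | 57.7 | 10.2 |
| birch | 20.0 | 57.5 | 6.1 |
| birch | 30.0 | 58.0 | 2.4 |
| birch | 40.0 | 58.2 | 1.1 |
| birch | 50.0 | 58.3 | 1.0 |
| maple | 5.00 | 46.6 | 50.1 |
| maple | 15.0 | 62.0 | 30.0 |
| maple | 30.0 | 67.0 | 22.1 |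
| maple | 40.0 | 67.5 | 18.4 |
| maple | 60.0 | 69.8 | 14.2 |
| maple | 80.0 | 68.6 | 12.4 |
| maple | 120 | 69.4 | 7.2 |

(readings scatter by 0.5 percentage points)

- Thursday's: at 80 min take out 90% of the target then present, then wait 80 min
- Friday's: at 80 min raise the temperature by 20 K, then wait 80 min
- Monday's: at 80 min add free catalyst, 100% of the amount charged, then wait 80 min
- Wednesday's: change nothing and wait 80 min more

- removed target is counted in
- the earlier runs were read with a standard deviation of 0.5 percentage points
- additions bring no volume worth counting

1. target, in percent of the substrate first charged, at 80 min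
2. the remedy with the largest gain of target, or "none" below 2 percentage points (Thursday's / Friday's / Monday's / Wednesday's / none)
3. target present, with what was taken out counted in, in percent of the substrate first charged, after Monday's
4. target present, with what was taken out counted in, in percent of the substrate first charged, after Wednesday's

- Time stops paying in the birch flask at 35 °C, and I follow one molecule of substrate to see when. Between 20.0 min and 40.0 min substrate falls from 6.1% to 1.1% while target moves from 57.5% to 58.2%, so a molecule lost there reaches target with a chance of about 14.0%, as read.
- Target comes from substrate, so I hold the gain of a remedy against the substrate present when it acts, and two times give that amount.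
- The first is the tail half-life, the time in which late [substrate] halves, read as a first-order decay from those readings: 8.09 min.
- The second is the 40.0 min from the reading at 40.0 min to the look at 80 min, which makes 4.94 tail half-lives.
- I reckon 0.0358% of substrate at 80 min. The reading behind it carries a scatter of 0.5 percentage points, but twice that amount, 0.0716%, still lies below the margin of 2 points, so I expect no useful remedy.
- The forecast gives 58.2% (57.7% to 58.8%), 58.3% after Monday's, 58.2% after Wednesday's, and none as the best remedy: “Nothing is left to convert”.
- The birch flask gives 58.3%, 58.4% after Monday's, 58.3% after Wednesday's, and none as the best remedy.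

    substrate + free catalyst → free catalyst + target (k = 38.0 /M/s, Ea = 37.0 kJ/mol)
    2 free catalyst → spent catalyst A (k = 19.0 /M/s, Ea = 39.0 kJ/mol)
    substrate + free catalyst → spent catalyst B (k = 0.0770 /M/s, Ea = 47.0 kJ/mol)
    substrate → side product (k = 0.00130 /s, Ea = 102 kJ/mol)
    (constants at 35 °C)

- The birch flask holds 0.037% of substrate at 80.0 min, and Monday's gain of 0.028 points stays below that. In the neighbour flask with 0.05 mol% of free catalyst, a quarter of the birch loading, 80 min is 9.89 tail half-lives, which reckons 0.105% of the charge; that neighbour flask stores 0.14%, with target at 21.6%. Ten times the time adds 89.0 tail half-lives to the birch flask: substrate goes to 0%, target stands at 58.3%, and free catalyst still falls from 1.00% to 0.202% of its charge by 800 min.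

(The runs are simulated on assumed constants, and the scatter is random.)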